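**Plan**

Numbering: C1 ester carbon, C2 its CH2, C3 hemiketal carbon, C4 (CHMe), C5 (CH2), C6 (quaternary C–O), O–O between C6 and C3, chain C7–C16 with phenyl on C16.
Retrosynthesis: with a temporary tert-butoxycarbonyl group on C4, the 1,2-dioxan-3-ol is cut at C4–C5, C6–O and O–C3 in one operation. This works because C3/C4 are a ketone and its α-carbon, C5/C6 are the CH2 and the substituted carbon of a 1,1-disubstituted alkene, and the two pairs are bridged only by O–O.
The pieces are keto diester 19 (cut at C2–C3), diene 13 (cut at C7–C8, C9–C10 and C14–C15) and O2.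
Forward: the chain is joined at C7–C8 (Evans alkylation), C14–C15 (acetylide alkylation) and C9–C10 (copper-catalysed Grignard coupling); the only ring, the 1,2-dioxane, arises in step 8, and the temporary ester leaves as CO2 in step 9.
Stereochemistry: C8 comes from the (R)-benzyloxazolidinone auxiliary and the Z-alkene from Lindlar semihydrogenation. C6 forms without control and its epimer is removed by chromatography; C4 is set by protonation and equilibration after decarboxylation, and C3 follows as the anomerically preferred hemiketal.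

Key step: step 8

Remark: 14 is taken as a purchasable malonic half-ester and, like 19, is used as the racemate; this is immaterial because C4 becomes quaternary in step 8 and is re-formed by protonation in step 9.

**Step 1**
Reactants: 1 (4R)-4-benzyl-3-propanoyl-1,3-oxazolidin-2-one; 2 3-bromo-2-methylprop-1-ene
Product: 4 (4R)-4-benzyl-3-[(2S)-2,4-dimethylpent-4-enoyl]-1,3-oxazolidin-2-one, via sodium enolate 3 (not isolated)
Conditions: NaN(SiMe3)2 (1.1 equiv), THF, −78 °C; then 2 (3 equiv), −78 → −40 °C
Reagents that add atoms: 3-bromo-2-methylprop-1-ene (2), C=C(C)CBr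
Why: Evans asymmetric alkylation: the sodium-chelated (Z)-enolate 3 is alkylated by the allylic bromide on the face opposite the benzyl group, which sets the new methyl-bearing centre (later C8) as S.

**Step 2**
Reactants: 4 (4R)-4-benzyl-3-[(2S)-2,4-dimethylpent-4-enoyl]-1,3-oxazolidin-2-one
Product: 5 (2S)-2,4-dimethylpent-4-en-1-ol
Conditions: LiBH4, MeOH (1.1 equiv), Et2O, 0 °C
Reagents that add atoms: none
Why: Reductive cleavage of the N-acyl oxazolidinone: hydride attacks the exocyclic imide carbonyl, giving the primary alcohol and the recoverable auxiliary without touching the stereocentre or the alkene.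

**Step 3**
Reactants: 5 (2S)-2,4-dimethylpent-4-en-1-ol
Product: 6 (2S)-2,4-dimethylpent-4-en-1-yl 4-methylbenzenesulfonate
Conditions: TsCl, Et3N, DMAP (cat.), CH2Cl2, 0 → 23 °C
Reagents that add atoms: 4-methylbenzenesulfonyl chloride, Cc1ccc(cc1)S(=O)(=O)Cl
Why: Sulfonylation (tosylation) of an unhindered primary alcohol turns the future C9 into a leaving group without touching any bond at the stereocentre.

**Step 4**
Reactants: 7 ethynylbenzene; 8 1-bromo-5-chloropentane
Product: 10 (7-chlorohept-1-yn-1-yl)benzene, via lithium phenylacetylide 9 (not isolated)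
Conditions: n-BuLi, THF, −78 °C; then 8 (1.2 equiv), DMPU, −78 → 23 °C
Reagents that add atoms: 1-bromo-5-chloropentane (8), ClCCCCCBr
Why: SN2 alkylation of a lithium acetylide in a dipolar co-solvent; the primary bromide is displaced much faster than the chloride, which stays as the handle for the Grignard reagent.

**Step 5**
Reactants: 10 (7-chlorohept-1-yn-1-yl)benzene
Product: 11 [(1Z)-7-chlorohept-1-en-1-yl]benzene
Conditions: H2 (1 atm), Pd/CaCO3 poisoned with Pb(OAc)2 (Lindlar catalyst), quinoline, hexane, 23 °C, stopped after 1 equiv H2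
Reagents that add atoms: none
Why: Lindlar semihydrogenation: syn delivery of H2 on the poisoned palladium surface should give the Z-alkene; no other alkene is present at this stage and the alkyl chloride is inert.

**Step 6**
Reactants: 11 [(1Z)-7-chlorohept-1-en-1-yl]benzene; 6 (2S)-2,4-dimethylpent-4-en-1-yl 4-methylbenzenesulfonate
Product: 13 (4R,11Z)-2,4-dimethyl-12-phenyldodeca-1,11-diene, via Grignard reagent 12 (not isolated)
Conditions: 11 (1.5 equiv), Mg (I2-activated), THF, 60 °C; then 6, Li2CuCl4 (5 mol%), THF, −78 → 23 °C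
Reagents that add atoms: none
Why: Copper-catalysed cross-coupling of a primary alkyl Grignard reagent with a primary tosylate forms C9–C10 at the CH2 next to the stereocentre, which is untouched (its descriptor becomes R only because the CIP priorities change); both alkenes are inert.

**Step 7**
Reactants: 14 3-tert-butoxy-2-methyl-3-oxopropanoic acid; 15 potassium 3-methoxy-3-oxopropanoate
Product: 19 1-tert-butyl 5-methyl 2-methyl-3-oxopentanedioate, via imidazolide 16 (not isolated), via magnesium malonate 17 (not isolated), via acylmalonic half-acid 18 (not isolated)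
Conditions: 14, CDI (1.1 equiv), THF, 23 °C; separately 15 (2 equiv), MgCl2 (1 equiv), THF/MeCN, 23 → 50 °C; combined, 23 °C; then 1 M HCl
Reagents that add atoms: potassium 3-methoxy-3-oxopropanoate (15), COC(=O)CC(=O)[O-].[K+]
Why: Decarboxylative Claisen condensation of a magnesium malonate half-ester with an acyl imidazolide: 17 is C-acylated by 16 under neutral conditions and the resulting 18 loses CO2 on acidification to give the β-keto ester.

**Step 8**
Reactants: 19 1-tert-butyl 5-methyl 2-methyl-3-oxopentanedioate; 13 (4R,11Z)-2,4-dimethyl-12-phenyldodeca-1,11-diene; 20 dioxygen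
Product: 22 tert-butyl 3-hydroxy-3-(2-methoxy-2-oxoethyl)-4,6-dimethyl-6-[(2R,9Z)-2-methyl-10-phenyldec-9-en-1-yl]-1,2-dioxane-4-carboxylate (mixture of diastereomers at the ring carbons), via hydroperoxy ketone 21 (not isolated)
Conditions: 19 (3 equiv), Mn(OAc)3·2H2O (20 mol%), O2 (1 atm), AcOH, 23 °C
Reagents that add atoms: dioxygen (20), O=O
Why: Mn(OAc)3 converts 19 into its trivalent manganese enolate at the methyl-bearing C4, loss of divalent manganese gives the electrophilic tertiary C4 radical, this adds to the unsubstituted CH2 terminus of the 1,1-disubstituted alkene of 13 (C4–C5), the tertiary C6 radical is captured by O2 (C6–O), and the peroxyl radical is reduced by divalent manganese, which regenerates the oxidant and gives hydroperoxide 21. The closest known reaction type is the Mn(OAc)3-catalysed aerobic annulation of 2-substituted 1,3-dicarbonyl compounds with 1,1-disubstituted alkenes and O2 to 1,2-dioxan-3-ols. The 1,2-dioxane closes by 6-exo-trig addition of the terminal hydroperoxide oxygen to the C3 ketone (C3–O), the only ketone of 21. No element controls C4 or C6 (C4 is erased again in step 9 and C6 sees only the remote C8 centre), and C3 settles under ring–chain equilibration as the hemiketal with axial OH, so 22 is carried on as a mixture. The step needs oxidation at C4 and not at the C2 methylene: the C4 enolate is the more electron-rich and should give a free tertiary radical without assistance from the alkene, whereas the C2 enolate reacts mainly with electron-rich alkenes, which biases but does not guarantee the site. It also needs attack at the methallyl terminus and not at the styrene: the radical finds an unhindered CH2 that leads to a tertiary radical, while both carbons of the cis-1,2-disubstituted styrene are shielded, and 19 is used in excess so that 13 is consumed.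

**Step 9**
Reactants: 22 tert-butyl 3-hydroxy-3-(2-methoxy-2-oxoethyl)-4,6-dimethyl-6-[(2R,9Z)-2-methyl-10-phenyldec-9-en-1-yl]-1,2-dioxane-4-carboxylate
Product: 24 methyl 2-[(3S,4R,6S)-3-hydroxy-4,6-dimethyl-6-[(2R,9Z)-2-methyl-10-phenyldec-9-en-1-yl]-1,2-dioxan-3-yl]acetate, via carboxylic acid 23 (not isolated)
Conditions: CF3CO2H/CH2Cl2 (1:4), 0 → 23 °C; then preparative HPLC (SiO2)
Reagents that add atoms: none
Why: Acidolysis of the tert-butyl ester (loss of 2-methylpropene) gives 23, which should lose CO2 at room temperature through its ring-opened β-keto acid tautomer; C4 is then set by protonation and equilibrates through the open-chain ketone towards an equatorial methyl, C3 re-closes with axial OH and equatorial CH2CO2Me as in the target, and the (3S,4R,6S) isomer is separated from its C6 and C4 epimers, the C4 epimer being recyclable by re-equilibration in the same acid.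

**Compound list**

1 | (4R)-4-benzyl-3-propanoyl-1,3-oxazolidin-2-one | CCC(=O)N1C(=O)OC[C@H]1Cc1ccccc1 | starting material
2 | 3-bromo-2-methylprop-1-ene | C=C(C)CBr | starting material
3 | sodium (1Z)-1-[(4R)-4-benzyl-2-oxo-1,3-oxazolidin-3-yl]prop-1-en-1-olate | C/C=C(\[O-])N1C(=O)OC[C@H]1Cc1ccccc1.[Na+] | intermediate (not isolated)
4 | (4R)-4-benzyl-3-[(2S)-2,4-dimethylpent-4-enoyl]-1,3-oxazolidin-2-one | C=C(C)C[C@H](C)C(=O)N1C(=O)OC[C@H]1Cc1ccccc1 | intermediate
5 | (2S)-2,4-dimethylpent-4-en-1-ol | C=C(C)C[C@H](C)CO | intermediate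
6 | (2S)-2,4-dimethylpent-4-en-1-yl 4-methylbenzenesulfonate | C=C(C)C[C@H](C)COS(=O)(=O)c1ccc(C)cc1 | intermediate
7 | ethynylbenzene | C#Cc1ccccc1 | starting material
8 | 1-bromo-5-chloropentane | ClCCCCCBr | starting material
9 | lithium phenylacetylide | [Li+].[C-]#Cc1ccccc1 | intermediate (not isolated)
10 | (7-chlorohept-1-yn-1-yl)benzene | ClCCCCCC#Cc1ccccc1 | intermediate
11 | [(1Z)-7-chlorohept-1-en-1-yl]benzene | ClCCCCC/C=C\c1ccccc1 | intermediate
12 | [(6Z)-7-phenylhept-6-en-1-yl]magnesium chloride | Cl[Mg]CCCCC/C=C\c1ccccc1 | intermediate (not isolated)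
13 | (4R,11Z)-2,4-dimethyl-12-phenyldodeca-1,11-diene | C=C(C)C[C@H](C)CCCCCC/C=C\c1ccccc1 | intermediate
14 | 3-tert-butoxy-2-methyl-3-oxopropanoic acid (racemic) | CC(C(O)=O)C(=O)OC(C)(C)C | starting material
15 | potassium 3-methoxy-3-oxopropanoate | COC(=O)CC(=O)[O-].[K+] | starting material
16 | tert-butyl 3-(1H-imidazol-1-yl)-2-methyl-3-oxopropanoate | CC(C(=O)OC(C)(C)C)C(=O)n1ccnc1 | intermediate (not isolated)
17 | magnesium bis(3-methoxy-3-oxopropanoate) | COC(=O)CC(=O)[O-].COC(=O)CC(=O)[O-].[Mg+2] | intermediate (not isolated)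
18 | 5-tert-butoxy-2-(methoxycarbonyl)-4-methyl-3,5-dioxopentanoic acid | COC(=O)C(C(=O)O)C(=O)C(C)C(=O)OC(C)(C)C | intermediate (not isolated)
19 | 1-tert-butyl 5-methyl 2-methyl-3-oxopentanedioate (racemic) | COC(=O)CC(=O)C(C)C(=O)OC(C)(C)C | intermediate
20 | dioxygen | O=O | starting material
21 | 1-tert-butyl 5-methyl 2-[(4R,11Z)-2-hydroperoxy-2,4-dimethyl-12-phenyldodec-11-en-1-yl]-2-methyl-3-oxopentanedioate (mixture at the two new centres) | COC(=O)CC(=O)C(C)(CC(C)(OO)C[C@H](C)CCCCCC/C=C\c1ccccc1)C(=O)OC(C)(C)C | intermediate (not isolated)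
22 | tert-butyl 3-hydroxy-3-(2-methoxy-2-oxoethyl)-4,6-dimethyl-6-[(2R,9Z)-2-methyl-10-phenyldec-9-en-1-yl]-1,2-dioxane-4-carboxylate (mixture at the ring carbons) | COC(=O)CC1(O)OOC(C)(C[C@H](C)CCCCCC/C=C\c2ccccc2)CC1(C)C(=O)OC(C)(C)C | intermediate
23 | 3-hydroxy-3-(2-methoxy-2-oxoethyl)-4,6-dimethyl-6-[(2R,9Z)-2-methyl-10-phenyldec-9-en-1-yl]-1,2-dioxane-4-carboxylic acid (mixture at the ring carbons) | COC(=O)CC1(O)OOC(C)(C[C@H](C)CCCCCC/C=C\c2ccccc2)CC1(C)C(=O)O | intermediate (not isolated)
24 | methyl 2-[(3S,4R,6S)-3-hydroxy-4,6-dimethyl-6-[(2R,9Z)-2-methyl-10-phenyldec-9-en-1-yl]-1,2-dioxan-3-yl]acetate | COC(=O)C[C@]1(O)OO[C@@](C)(C[C@H](C)CCCCCC/C=C\c2ccccc2)C[C@H]1C | target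

**Count and risks**

Total step count: 9. Longest linear sequence: 6 steps (1, 2, 3, 6, 8, 9).

Steps most likely to fail:

1. Step 8. Enolisation and oxidation at the unsubstituted C2 methylene of 19, or capture of the C4 radical by O2 before it reaches the alkene, may compete with C4–C5 bond formation. The fallback sets out from 19 and returns at 23. The tert-butyl ester is cleaved first (CF3CO2H, CH2Cl2, 0 °C), while no peroxide or styrene is present, to give 5-methoxy-2-methyl-3,5-dioxopentanoic acid F1, used cold at once. Its carboxylate binds manganese, and Mn(O2CC5H4N)3 (manganese tris(pyridine-2-carboxylate)) in DMF at 0 °C is known to turn β-keto acids into their α-radicals under conditions that leave simple β-keto esters alone, so C4 should be the only site oxidised. Addition to 13 under O2 should then give the open-chain adduct 2-[(4R,11Z)-2-hydroperoxy-2,4-dimethyl-12-phenyldodec-11-en-1-yl]-5-methoxy-2-methyl-3,5-dioxopentanoic acid F2, which closes to 23 and loses CO2 as in step 9.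

2. Step 9. Acid may ionise or rearrange the peroxy hemiketal, or CF3CO2H may add across the cis-styrene, while the ester is being cleaved. The fallback sets out from 13, uses a fluoride-labile temporary ester and returns at 23.
   - Heating 2,2,5-trimethyl-1,3-dioxane-4,6-dione with 2-(trimethylsilyl)ethanol (toluene, 90 °C) should give 2-methyl-3-oxo-3-[2-(trimethylsilyl)ethoxy]propanoic acid F3.
   - As in step 7, CDI gives 2-(trimethylsilyl)ethyl 3-(1H-imidazol-1-yl)-2-methyl-3-oxopropanoate F4, which acylates 17 to 2-(methoxycarbonyl)-4-methyl-3,5-dioxo-5-[2-(trimethylsilyl)ethoxy]pentanoic acid F5; loss of CO2 gives 5-methyl 1-[2-(trimethylsilyl)ethyl] 2-methyl-3-oxopentanedioate F6.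
   - Annulation of F6 with 13 and O2 under the conditions of step 8 should give, through 5-methyl 1-[2-(trimethylsilyl)ethyl] 2-[(4R,11Z)-2-hydroperoxy-2,4-dimethyl-12-phenyldodec-11-en-1-yl]-2-methyl-3-oxopentanedioate F7, the dioxanol 2-(trimethylsilyl)ethyl 3-hydroxy-3-(2-methoxy-2-oxoethyl)-4,6-dimethyl-6-[(2R,9Z)-2-methyl-10-phenyldec-9-en-1-yl]-1,2-dioxane-4-carboxylate F8.
   - Bu4NF in THF at 0 °C then releases 23 with loss of ethene and Me3SiF, without strong acid.

3. Step 7. Imidazolide 16 may be deprotonated at its acidic methine (ketene formation, self-condensation) instead of C-acylating 17. The fallback sets out from 14 and returns at 19. Acid 14 is coupled with 2,2-dimethyl-1,3-dioxane-4,6-dione (DCC, DMAP, CH2Cl2, 0 → 23 °C) to give tert-butyl 3-(2,2-dimethyl-4,6-dioxo-1,3-dioxan-5-yl)-2-methyl-3-oxopropanoate F9. Heating F9 in MeOH (65 °C) opens the dioxanedione with loss of acetone and CO2 to give 19.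

**Further compounds**

F1 | step 8 | 5-methoxy-2-methyl-3,5-dioxopentanoic acid | COC(=O)CC(=O)C(C)C(=O)O
F2 | step 8 | 2-[(4R,11Z)-2-hydroperoxy-2,4-dimethyl-12-phenyldodec-11-en-1-yl]-5-methoxy-2-methyl-3,5-dioxopentanoic acid | COC(=O)CC(=O)C(C)(CC(C)(OO)C[C@H](C)CCCCCC/C=C\c1ccccc1)C(=O)O
F3 | step 9 | 2-methyl-3-oxo-3-[2-(trimethylsilyl)ethoxy]propanoic acid | CC(C(=O)O)C(=O)OCC[Si](C)(C)C
F4 | step 9 | 2-(trimethylsilyl)ethyl 3-(1H-imidazol-1-yl)-2-methyl-3-oxopropanoate | CC(C(=O)OCC[Si](C)(C)C)C(=O)n1ccnc1
F5 | step 9 | 2-(methoxycarbonyl)-4-methyl-3,5-dioxo-5-[2-(trimethylsilyl)ethoxy]pentanoic acid | COC(=O)C(C(=O)O)C(=O)C(C)C(=O)OCC[Si](C)(C)C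
F6 | step 9 | 5-methyl 1-[2-(trimethylsilyl)ethyl] 2-methyl-3-oxopentanedioate | COC(=O)CC(=O)C(C)C(=O)OCC[Si](C)(C)C
F7 | step 9 | 5-methyl 1-[2-(trimethylsilyl)ethyl] 2-[(4R,11Z)-2-hydroperoxy-2,4-dimethyl-12-phenyldodec-11-en-1-yl]-2-methyl-3-oxopentanedioate | COC(=O)CC(=O)C(C)(CC(C)(OO)C[C@H](C)CCCCCC/C=C\c1ccccc1)C(=O)OCC[Si](C)(C)C
F8 | step 9 | 2-(trimethylsilyl)ethyl 3-hydroxy-3-(2-methoxy-2-oxoethyl)-4,6-dimethyl-6-[(2R,9Z)-2-methyl-10-phenyldec-9-en-1-yl]-1,2-dioxane-4-carboxylate | COC(=O)CC1(O)OOC(C)(C[C@H](C)CCCCCC/C=C\c2ccccc2)CC1(C)C(=O)OCC[Si](C)(C)C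
F9 | step 7 | tert-butyl 3-(2,2-dimethyl-4,6-dioxo-1,3-dioxan-5-yl)-2-methyl-3-oxopropanoate | CC(C(=O)OC(C)(C)C)C(=O)C1C(=O)OC(C)(C)OC1=O
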